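The route rests on cutting ring B (C1–C5, C10) across C1–C10 and C4–C5. A Lewis-acid Diels–Alder reaction between (Z)-3-silyloxypenta-1,3-diene (C1–C4, C15) and a carene-derived (5R,6R)-cyclohexenone that already holds ring A (C5–C10), the isopropenyl group and C14 closes ring B in one operation and sets C4, C5 and C10. It exploits the 1,4-relation between the C3 oxygen and C10, which carries the C9 carbonyl, and the cis C5–C10 junction with the quaternary C5. C4 and C10 are epimerisable, so all adduct isomers converge on one cis-diketone. Ring A comes from (+)-3-carene by cyclopropane opening.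

Key step: step 5

Remark: eremophilane numbering is used (ring B = C1–C5 and C10; ring A = C5–C10; C11–C13 = isopropenyl on C7; C14 on C5; C15 on C4), β is the face of C14, and commercial (+)-3-carene is taken as the (1S,6R) enantiomer.

Step 1
Reactants: 1 (+)-3-carene, (1S,6R)-3,7,7-trimethylbicyclo[4.1.0]hept-3-ene
Product: 2 car-3-en-5-one, (1R,6S)-4,7,7-trimethylbicyclo[4.1.0]hept-3-en-2-one
Conditions: t-BuOOH (70% aq, 5 equiv), Rh2(cap)4 (0.5 mol %), K2CO3 (0.5 equiv), CH2Cl2, rt
Reagents that add atoms: tert-butyl hydroperoxide, CC(C)(C)OO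
Why: Allylic C–H oxidation (dirhodium caprolactamate/TBHP) should take the ring methylene between the alkene CH and the cyclopropane, giving the β-methyl enone conjugated with the three-membered ring; no stereocentre is touched.

Step 2
Reactants: 2 car-3-en-5-one
Product: 5 (S)-3-methyl-5-(prop-1-en-2-yl)cyclohex-2-en-1-one, via iodo silyl dienol ether 3 (not isolated), via silyl dienol ether 4 (not isolated)
Conditions: TMSI, CH2Cl2, −40 °C; then DBU, 0 °C → rt; then 1 M HCl, THF, 0 °C
Reagents that add atoms: none
Why: Silyl iodide opening of a cyclopropyl ketone: O-silylation and iodide attack at the tertiary carbon cleave the C8–C11 bond that overlaps with the enone π-system, DBU then removes HI by E2 at a methyl group (Hofmann direction for a tertiary iodide and a bulky base) to give the isopropenyl group, and acid hydrolysis of the dienol ether returns the enone; the C7 stereocentre of 2 is kept.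

Step 3
Reactants: 5 (S)-3-methyl-5-(prop-1-en-2-yl)cyclohex-2-en-1-one
Product: 8 (5R,6R)-3-methyl-5-(prop-1-en-2-yl)-6-[(triisopropylsilyl)oxy]cyclohex-2-en-1-one, via lithium dienolate 6 (not isolated), via TIPS dienol ether 7 (not isolated)
Conditions: LDA, THF, −78 °C; TIPSOTf, −78 → 0 °C; then mCPBA, CH2Cl2, −20 °C
Reagents that add atoms: triisopropylsilyl triflate, CC(C)[Si](C(C)C)(C(C)C)OS(=O)(=O)C(F)(F)F; mCPBA, OOC(=O)c1cccc(Cl)c1
Why: Kinetic α′-deprotonation and O-silylation give the cross-conjugated 2-silyloxydiene, and Rubottom oxidation (epoxidation of the electron-rich enol ether on the face anti to the isopropenyl group, then 1,4-silyl shift) should give the trans α′-silyloxy enone, whose oxygen later becomes the C8 ketone.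

Step 4
Reactants: 9 pent-1-en-3-one (ethyl vinyl ketone)
Product: 10 (Z)-tert-butyldimethyl(penta-1,3-dien-3-yloxy)silane
Conditions: TBSOTf, Et3N, Et2O, 0 °C
Reagents that add atoms: tert-butyldimethylsilyl triflate, CC(C)(C)[Si](C)(C)OS(=O)(=O)C(F)(F)F
Why: Soft enolisation of the ethyl ketone with silyl triflate and amine gives the (Z)-2-silyloxydiene; its geometry is not critical because C4 is equilibrated later.

Step 5
Reactants: 8 (5R,6R)-3-methyl-5-(prop-1-en-2-yl)-6-[(triisopropylsilyl)oxy]cyclohex-2-en-1-one; 10 (Z)-tert-butyldimethyl(penta-1,3-dien-3-yloxy)silane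
Product: 12 8α-(triisopropylsilyloxy)-7αH,10βH-eremophil-11-ene-3,9-dione (4β,5β-dimethyl, cis-fused), via Diels–Alder silyl enol ether 11 (not isolated)
Conditions: AlBr3/AlMe3 (5:1, 0.3 equiv), toluene/CH2Cl2, −20 → 0 °C; then NaOMe (0.2 equiv), MeOH, 0 °C → rt
Reagents that add atoms: none
Why: The Lewis acid binds the C9 carbonyl of 8, the silyl enol ether terminus C4 of 10 attacks the β-carbon C5 while C1 bonds to C10 in a concerted but asynchronous [4+2], so the oxygen ends at C3, para to the carbonyl-bearing C10. The closest known type is the mixed-Lewis-acid (AlBr3/AlMe3) Diels–Alder reaction of 2-silyloxydienes with β-substituted cyclohexenones that builds quaternary ring-fusion carbons. Ring B (C1–C5, C10) is closed by intermolecular [4+2] cycloaddition onto the preformed ring A; should the process be stepwise, the second bond C1–C10 forms by 6-endo-trig attack of the C10 enolate on the silyloxyallyl cation. At C5 the diene adds to the face anti to the C7 isopropenyl group (axial attack on the half-chair, as with carvone), so C14 ends β; at C10 suprafacial addition puts H-10 cis to C14, and methoxide keeps the cis junction because the trans isomer would force C14 and the isopropenyl group 1,3-diaxial. At C4 the endo adduct 11 has C15 α, but C4 is α to the C3 ketone set free by methanolysis and should equilibrate to the equatorial 4β-methyl, because an axial C15 would point into the concave face of the cis-decalin; C8 likewise stays equatorial. The only kinetic selectivities needed are therefore the regiochemistry (polarisation of diene and enone) and the π-face at C5 (C7 stereocentre), since diene geometry, endo/exo ratio and C4/C10 epimers all converge on 12.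

Step 6
Reactants: 12 8α-(triisopropylsilyloxy)-7αH,10βH-eremophil-11-ene-3,9-dione
Product: 13 8α-(triisopropylsilyloxy)-7αH,10βH-eremophil-11-ene-3α,9β-diol
Conditions: Al(Oi-Pr)3 (4 equiv), i-PrOH/toluene, 90 °C, slow distillation of acetone; then acetone (0.1 equiv), 90 °C to constant epimer ratio
Reagents that add atoms: none
Why: Meerwein–Ponndorf–Verley reduction is reversible (Oppenauer back-reaction), so both carbinol centres should settle at the equatorial epimers, 3α-OH trans to C15 and free of the 1,3-diaxial clash with C14, and 9β-OH on the convex face away from the axial C4–H; the C8 silyl ether is inert.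

Step 7
Reactants: 13 8α-(triisopropylsilyloxy)-7αH,10βH-eremophil-11-ene-3α,9β-diol
Product: 14 3α,9β-bis(3-methylbut-2-enoyloxy)-8α-(triisopropylsilyloxy)-7αH,10βH-eremophil-11-ene
Conditions: 3-methylbut-2-enoyl chloride (5 equiv), pyridine, DMAP (cat.), CH2Cl2, 0 → 40 °C
Reagents that add atoms: 3-methylbut-2-enoyl chloride, CC(C)=CC(=O)Cl
Why: DMAP-catalysed acylation of both equatorial alcohols; pyridine instead of a trialkylamine limits ketene formation and deconjugation of the senecioyl group.

Step 8
Reactants: 14 3α,9β-bis(3-methylbut-2-enoyloxy)-8α-(triisopropylsilyloxy)-7αH,10βH-eremophil-11-ene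
Product: 15 3α,9β-bis(3-methylbut-2-enoyloxy)-7αH,10βH-eremophil-11-en-8α-ol
Conditions: HF·pyridine, THF/pyridine, 0 °C → rt
Reagents that add atoms: none
Why: Acidic fluoride cleaves the Si–O bond without forming an alkoxide, so the C9 ester should not migrate to O8, and the isopropenyl group and the enoates are inert.

Step 9
Reactants: 15 3α,9β-bis(3-methylbut-2-enoyloxy)-7αH,10βH-eremophil-11-en-8α-ol
Product: 16 3α,9β-bis(3-methylbut-2-enoyloxy)-7αH,10βH-eremophil-11-en-8-one (CNP0264508.1)
Conditions: Dess–Martin periodinane, NaHCO3, CH2Cl2, 0 °C → rt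
Reagents that add atoms: none
Why: Dess–Martin oxidation of the secondary alcohol under buffered, non-enolising conditions should give the C8 ketone without epimerising C7 or C9 and without moving the 11,12-double bond into conjugation.

Compound list
1 | (+)-3-carene, (1S,6R)-3,7,7-trimethylbicyclo[4.1.0]hept-3-ene | CC1=CC[C@@H]2[C@H](C1)C2(C)C | starting material
2 | car-3-en-5-one, (1R,6S)-4,7,7-trimethylbicyclo[4.1.0]hept-3-en-2-one | CC1=CC(=O)[C@@H]2[C@H](C1)C2(C)C | intermediate
3 | trimethylsilyl dienol ether of (5S)-5-(2-iodopropan-2-yl)-3-methylcyclohex-2-enone (O-silyl on C1, double bonds C1=C6 and C2=C3) | CC1=CC(O[Si](C)(C)C)=C[C@H](C1)C(C)(C)I | intermediate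
4 | trimethylsilyl dienol ether of (5S)-3-methyl-5-(prop-1-en-2-yl)cyclohex-2-enone (O-silyl on C1, double bonds C1=C6 and C2=C3) | CC1=CC(O[Si](C)(C)C)=C[C@H](C1)C(C)=C | intermediate
5 | (S)-3-methyl-5-(prop-1-en-2-yl)cyclohex-2-en-1-one | CC1=CC(=O)C[C@H](C1)C(C)=C | intermediate
6 | lithium cross-conjugated dienolate of 5 (O–Li on C1, double bonds C1=C6 and C2=C3, 5S) | CC1=CC(O[Li])=C[C@H](C1)C(C)=C | intermediate
7 | triisopropylsilyl dienol ether of 5 (O-silyl on C1, double bonds C1=C6 and C2=C3, 5S) | CC1=CC(O[Si](C(C)C)(C(C)C)C(C)C)=C[C@H](C1)C(C)=C | intermediate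
8 | (5R,6R)-3-methyl-5-(prop-1-en-2-yl)-6-[(triisopropylsilyl)oxy]cyclohex-2-en-1-one | CC1=CC(=O)[C@H](O[Si](C(C)C)(C(C)C)C(C)C)[C@H](C1)C(C)=C | intermediate
9 | pent-1-en-3-one (ethyl vinyl ketone) | CCC(=O)C=C | starting material
10 | (Z)-tert-butyldimethyl(penta-1,3-dien-3-yloxy)silane | C=C/C(=C/C)O[Si](C)(C)C(C)(C)C | intermediate
11 | 4-epi-3-(tert-butyldimethylsilyloxy)-8α-(triisopropylsilyloxy)-7αH,10βH-eremophila-2,11-dien-9-one (endo adduct, 4α-methyl, cis-fused) | C=C(C)[C@H]1C[C@@]2(C)[C@H](CC=C(O[Si](C)(C)C(C)(C)C)[C@H]2C)C(=O)[C@@H]1O[Si](C(C)C)(C(C)C)C(C)C | intermediate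
12 | 8α-(triisopropylsilyloxy)-7αH,10βH-eremophil-11-ene-3,9-dione (4β,5β-dimethyl, cis-fused) | C=C(C)[C@H]1C[C@@]2(C)[C@H](CCC(=O)[C@@H]2C)C(=O)[C@@H]1O[Si](C(C)C)(C(C)C)C(C)C | intermediate
13 | 8α-(triisopropylsilyloxy)-7αH,10βH-eremophil-11-ene-3α,9β-diol | C=C(C)[C@H]1C[C@@]2(C)[C@H](CC[C@@H](O)[C@@H]2C)[C@@H](O)[C@@H]1O[Si](C(C)C)(C(C)C)C(C)C | intermediate
14 | 3α,9β-bis(3-methylbut-2-enoyloxy)-8α-(triisopropylsilyloxy)-7αH,10βH-eremophil-11-ene | C=C(C)[C@H]1C[C@@]2(C)[C@H](CC[C@@H](OC(=O)C=C(C)C)[C@@H]2C)[C@@H](OC(=O)C=C(C)C)[C@@H]1O[Si](C(C)C)(C(C)C)C(C)C | intermediate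
15 | 3α,9β-bis(3-methylbut-2-enoyloxy)-7αH,10βH-eremophil-11-en-8α-ol | C=C(C)[C@H]1C[C@@]2(C)[C@H](CC[C@@H](OC(=O)C=C(C)C)[C@@H]2C)[C@@H](OC(=O)C=C(C)C)[C@@H]1O | intermediate
16 | 3α,9β-bis(3-methylbut-2-enoyloxy)-7αH,10βH-eremophil-11-en-8-one (CNP0264508.1) | C=C(C)[C@H]1C[C@@]2(C)[C@H](CC[C@@H](OC(=O)C=C(C)C)[C@@H]2C)[C@@H](OC(=O)C=C(C)C)C1=O | target

Total step count: 9. Longest linear sequence: 8 steps (steps 1, 2, 3, 5, 6, 7, 8, 9); step 4 is the one-step side branch to the diene.

Steps most likely to fail

Step 6. Hydride transfer to the hindered faces of C3 and C9 may be too slow for the epimers to equilibrate, so that the kinetic axial alcohols persist, and the aluminium alkoxide may trigger 1,2-silyl migration from O8 to O9. The fallback separates reduction from equilibration. It sets out from 12, which is reduced under kinetic control with L-Selectride (THF, −78 °C) to the diaxial 8α-(triisopropylsilyloxy)-7αH,10βH-eremophil-11-ene-3β,9α-diol F5. Both carbinol centres are then epimerised by ruthenium hydrogen-transfer catalysis (Shvo catalyst, toluene, 90 °C), which needs no aluminium alkoxide; the equilibrium should lie on the side of the diequatorial diol, and the route is rejoined at 13.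

Step 2. The HI elimination may take the ring hydrogen at C7 instead of a methyl hydrogen (isopropylidene instead of isopropenyl, with loss of the stereocentre), and any desilylated enolate may re-close the cyclopropane. The fallback replaces base-induced E2 by a syn-elimination. It sets out from 2, which is opened with benzeneselenol and catalytic ZnI2 (CH2Cl2, 0 °C) to the tertiary selenide (S)-3-methyl-5-[2-(phenylselanyl)propan-2-yl]cyclohex-2-en-1-one F1. Oxidation with H2O2/pyridine (CH2Cl2, 0 °C → rt) gives the selenoxide (5S)-3-methyl-5-[2-(phenylseleninyl)propan-2-yl]cyclohex-2-en-1-one F2, which should eliminate without base towards a methyl group, and the route is rejoined at 5.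

Step 5. The cycloaddition at the β,β-disubstituted enone may be sluggish, the Lewis acid may strip silyl groups, and the α′-silyloxy group, which sits on the face the diene must use, may erode the π-facial selectivity. The fallback runs the cycloaddition on the unhindered enone and introduces the C8 oxygen afterwards. It sets out from 5, which reacts with 10 under the same mixed Lewis acid to give 4-epi-3-(tert-butyldimethylsilyloxy)-7αH,10βH-eremophila-2,11-dien-9-one F3, with C3 still masked as its silyl enol ether. Kinetic deprotonation at C8 (LDA, THF, −78 °C) and hydroxylation with a Davis oxaziridine give the 8α-hydroxy ketone 4-epi-3-(tert-butyldimethylsilyloxy)-8α-hydroxy-7αH,10βH-eremophila-2,11-dien-9-one F4 (an 8β epimer would converge later under methoxide). Silylation with TIPSOTf/2,6-lutidine rejoins the route at 11, which the methoxide stage of step 5 converts into 12.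

Further compounds
F1 | step 2 | (S)-3-methyl-5-[2-(phenylselanyl)propan-2-yl]cyclohex-2-en-1-one | CC1=CC(=O)C[C@H](C1)C(C)(C)[Se]c1ccccc1
F2 | step 2 | (5S)-3-methyl-5-[2-(phenylseleninyl)propan-2-yl]cyclohex-2-en-1-one | CC1=CC(=O)C[C@H](C1)C(C)(C)[Se](=O)c1ccccc1
F3 | step 5 | 4-epi-3-(tert-butyldimethylsilyloxy)-7αH,10βH-eremophila-2,11-dien-9-one | C=C(C)[C@H]1C[C@@]2(C)[C@H](CC=C(O[Si](C)(C)C(C)(C)C)[C@H]2C)C(=O)C1
F4 | step 5 | 4-epi-3-(tert-butyldimethylsilyloxy)-8α-hydroxy-7αH,10βH-eremophila-2,11-dien-9-one | C=C(C)[C@H]1C[C@@]2(C)[C@H](CC=C(O[Si](C)(C)C(C)(C)C)[C@H]2C)C(=O)[C@@H]1O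
F5 | step 6 | 8α-(triisopropylsilyloxy)-7αH,10βH-eremophil-11-ene-3β,9α-diol | C=C(C)[C@H]1C[C@@]2(C)[C@H](CC[C@H](O)[C@@H]2C)[C@H](O)[C@@H]1O[Si](C(C)C)(C(C)C)C(C)C
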